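**Assumption:** the target has no stereocenters (it is 3,5,7‑trihydroxy‑4'‑methoxy‑8‑(1,1‑dimethylallyl)flavone, the reverse‑prenyl isomer of icaritin), so "single enantiomer" is moot. Commercial kaempferide is used as the starting material.

## Retrosynthetic overview
1. The C8–C(CH3)2CH=CH2 bond is made by a [3,3] aromatic Claisen rearrangement of the 7‑O‑prenyl ether. The γ‑carbon of an O‑prenyl group becomes the quaternary carbon, which gives the 1,1‑dimethylallyl group directly.
2. The 7‑O‑prenyl ether comes from selective alkylation of the most acidic phenol (7‑OH) of kaempferide, using prenyl bromide.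
3. Kaempferide already contains the flavonol core with the 4'‑OMe, so no rings are built. The only ring‑like event is the transient six‑membered Claisen transition state.

## Route

**Step 1**
Reactants: **1** kaempferide (3,5,7‑trihydroxy‑4'‑methoxyflavone) and **2** prenyl bromide (1‑bromo‑3‑methylbut‑2‑ene)
Product: **3** 7‑O‑prenylkaempferide (5,3‑dihydroxy‑4'‑methoxy‑7‑(3‑methylbut‑2‑enyloxy)flavone)
Conditions: **2** (1.05 equiv), K2CO3 (1.0 equiv), anhydrous DMF, 0 °C to rt, 4 h
Reagents that add atoms: prenyl bromide, CC(C)=CCBr
Why: Williamson O‑alkylation occurs at the most acidic and least hindered phenol (7‑OH, vinylogous carboxylic acid). The 5‑OH is H‑bonded to the C4 carbonyl, and the 3‑OH is less acidic, so with one equivalent of base and electrophile 7‑O‑alkylation dominates. No stereocenters are formed.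

**Step 2**
Reactant: **3** 7‑O‑prenylkaempferide
Product: **4** target, 8‑(1,1‑dimethylallyl)‑3,5,7‑trihydroxy‑4'‑methoxyflavone
Conditions: Eu(fod)3 (10 mol %), toluene, 80–100 °C, sealed tube, 12 h. The thermal alternative is N,N‑diethylaniline at 180–200 °C under microwave heating.
Reagents that add atoms: none (the reaction is an isomerization)
Why: this is an aromatic Claisen ([3,3]) rearrangement. The prenyl γ‑carbon (CMe2) bonds to the ortho carbon, and the resulting dienone tautomerizes to the phenol, giving the reverse prenyl group. C8 is favored over C6 because the chelated 5‑OH/C4=O fixes the Kekulé structure so that the C7–C8 bond has more double‑bond character. The product is achiral, and the 3‑OH, 5‑OH and 4'‑OMe are untouched.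

## Compound list
1 | kaempferide | COc1ccc(cc1)-c1oc2cc(O)cc(O)c2c(=O)c1O | starting material
2 | prenyl bromide (1‑bromo‑3‑methylbut‑2‑ene) | CC(C)=CCBr | starting material
3 | 7‑O‑prenylkaempferide | COc1ccc(cc1)-c1oc2cc(OCC=C(C)C)cc(O)c2c(=O)c1O | intermediate
4 | 8‑(1,1‑dimethylallyl)‑3,5,7‑trihydroxy‑4'‑methoxyflavone (no stereocenters) | C=CC(C)(C)c1c(O)cc(O)c2c(=O)c(O)c(-c3ccc(OC)cc3)oc12 | target

Atom check: 1 is C16H12O6. Adding C5H8 gives 3 (C21H20O6), and 4 is its isomer, C21H20O6.

## Totals
Total steps: 2. Longest linear sequence: 2 steps (from kaempferide).

## Three most likely failure points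
With only two steps, these are three risks spread across them.

1. **Step 1, chemoselectivity.** 3‑O‑ or 3,7‑di‑O‑prenylation could compete.
   - Fallback: switch to Mitsunobu etherification with prenol (PPh3, DIAD, THF), which is strongly selective for the most acidic 7‑OH.
2. **Step 2, C8 versus C6 regioselectivity.** The 6‑reverse‑prenyl isomer could form.
   - Fallback: avoid the Claisen. Protect 3‑OH and 7‑OH from kaempferide, iodinate C8 (NIS), then do a Pd‑catalysed α‑selective cross‑coupling with prenylboronic acid pinacol ester, followed by deprotection.
3. **Step 2, survival of the reverse prenyl group.** At high temperature the product can undergo [1,5]‑shift to the normal prenyl isomer or acid‑mediated cyclization to a chroman or dihydrofuran.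
   - Fallback: use BCl3‑mediated ortho‑Claisen at –78 to 0 °C in CH2Cl2 with a hindered base such as 2,6‑di‑tert‑butylpyridine. A further option is the Step 2 fallback in point 2.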